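The runs are calculated from invented constants; the scatter is artificial.

We begin from a leftover: the part of the rise in target that the flask has still to make when we look at it.

common to all: substrate 1.5 M; gas 60 mM (held)

|  | first nucleophile | temperature | remark | time |
|---|---|---|---|---|
| delta | 1.8 M | 70 °C | the very flask that is asked about, followed so far |  |
| epsilon | 1.8 M | 55 °C | run made earlier |  |
| flask | 1.80 M | 70 °C |  | 5.0 d |

- delta (time / h: target / %): 10.0: 9.0; 20.0: 10.4; 30.0: 11.6; 40.0: 11.2; 48.0: 11.3; 60.0: 11.9; 72.0: 11.8
- epsilon (time / h: target / %): 20.0: 4.4; 40.0: 5.1; 60.0: 6.1; 96.0: 6.7; 120: 7.3; 144: 7.2

(each reading ± 0.3 percentage points)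

- Monday's: at 5.0 d raise the temperature by 25 K, then wait 10 d
- Thursday's: change nothing and wait 10 d more
- Sunday's: at 5.0 d take out 90% of the target then present, then wait 10 d

- target, in percent of the substrate first charged, at 5.0 d
- which option adds most target ("none" when 2 percentage points or less is all one gets) (Monday's / Thursday's / Sunday's / none)
- target present, with what was taken out counted in, in percent of the substrate first charged, after Thursday's
- target present, with what was taken out counted in, in percent of the substrate first charged, after Sunday's

- in percentages every species weighs as the substrate in it: one self-condensation product counts as two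
- at the start none of second nucleophile is dissolved
- target taken out counts as made
- on the list of suspects stand: second nucleophile + intermediate -> other capture product; 2 substrate -> self-condensation product; gas <-> second nucleophile; substrate <-> intermediate; first nucleophile + intermediate -> target; intermediate -> side product

From 30.0 h on, the delta readings wander between 11.2% and 11.9%, so we take the last one, 11.8%, as the level, while at 20.0 h the gap to that level was 1.4 percentage points. If the gap closes by halves, it halves every 6.50 h.

The turnover count, the time of the look divided by that halving time, is then 18.5, and the leftover, the level times one half to that power, is far below the scatter of 0.3 points. The suspects list target formation as one-way, so taking target out should not pull more forward. Each option starts at that count, so we expect each to add less than 2 points. Our own reckoning is therefore 11.8% now and after either wait, with no option chosen.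

The forecast gives a little more: 12% now (range 11.6% to 12.6%), 12.4% after Thursday's and 12.4% after Sunday's, and its choice is none: “Heating has almost nothing left to act on”.

The flask gives 11.6% now, 11.6% after Thursday's and 11.6% after Sunday's, and the best choice is none, with Monday's, Thursday's and Sunday's adding 0 points, 0 points and 0 points.

    second nucleophile + intermediate → other capture product (k = 1300 M⁻¹ h⁻¹, Ea = 69.0 kJ mol⁻¹)
    2 substrate → self-condensation product (k = 0.0510 M⁻¹ h⁻¹, Ea = 85.0 kJ mol⁻¹)
    gas ⇌ second nucleophile, rate k3*(csat - [second nucleophile]) (kL = 0.860 h⁻¹)
    substrate ⇌ intermediate (K = 0.00270, k = 0.160 h⁻¹, Ea = 101 kJ mol⁻¹, ΔH = −1.00 kJ mol⁻¹)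
    first nucleophile + intermediate → target (k = 5.70 M⁻¹ h⁻¹, Ea = 79.0 kJ mol⁻¹)
    intermediate → side product (k = 0.0730 h⁻¹, Ea = 111 kJ mol⁻¹)
    (constants at 70 °C)

In this flask, at the turnover count of 18.5, substrate, the limiting reagent, stands at 0%, and half of the turnover of the capture by second nucleophile was done by 9.14 h, far earlier than the look at 5.0 d. In the epsilon flask, the same reckoning from its reading at 20.0 h and its last reading of 7.2% gives a halving time of 14.7 h and a count of 8.16 at 5.0 d, and its target there is 6.87%, against 6.98% at 144 h.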